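**Retrosynthetic overview**

1. Numbering: ring B (seven-membered) is C1(O-angeloyl)–C2H=C3(Me)–C4H2–C5(O-aroyl)–C6H–C7(Me); ring A (five-membered) is C6–C7–C8H2–C9H2–C10(OH)(i-Pr). The "β face" is the face of the C7 methyl. The feature used is that ring B carries oxygen on both C1 and C5, the two carbons that flank the C6–C7 fusion bond, so ring B is a C1–C5 five-carbon unit, oxygenated at both ends, laid across the C6–C7 edge of ring A.
2. Late disconnections: the C1 angelate and C5 4-hydroxybenzoate esters; C1–OH from the C2=C3–C1=O enone; C5–OH from a C5 ketone by reduction directed by the C10 hydroxyl; the trans ring fusion by equilibration of C6 next to the C5 ketone.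
3. Key disconnection: the ring B 1,5-dione comes from glycol cleavage of the C1–C5 bond of a cyclobutane-1,2-diol. That cyclobutane comes from a [2+2] photocycloaddition of 3-methylcyclopent-2-enone (C10=O, C6=C7) to the C1=C5 bond of 4-methyl-1,2-bis(trimethylsilyloxy)cyclopentene, forming C7–C1 and C6–C5.
4. Ring order: ring A is bought as the enone; the C1–C5 cyclopentene comes from an acyloin condensation; the cyclobutane is closed in the key step; C10(OH)(i-Pr) is installed on the rigid tricycle; ring B appears when the cyclobutane is cleaved.
5. Stereochemistry: C7 (absolute) is set in the photocycloaddition; C10, C6, C5 and C1 are relayed from C7; C1, C3 and C5 of the photoadduct are erased later.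

Key step: step 2

Assumption: the (S)-prolinol-derived oxazaborolidine–AlBr3 complex is taken to leave the Si face of the enone β-carbon (C7) open, by analogy with six-membered enones; if the opposite sense is found, the catalyst from (R)-prolinol is used.

Remark: 4 is expected to contain some of its C3 methyl epimer; the expected major epimer (methyl anti to the cyclobutane) is drawn throughout, and both converge in step 13, where C3 becomes sp2.

**Route**

Step 1
Reactants: 1 dimethyl 3-methylglutarate
Product: 2 4-methyl-1,2-bis(trimethylsilyloxy)cyclopent-1-ene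
Conditions: Na, Me3SiCl, toluene, reflux
Reagents that add atoms: chlorotrimethylsilane, C[Si](C)(C)Cl
Why: Rühlmann acyloin condensation, in which electron transfer from sodium couples the two ester carbonyls and Me3SiCl traps the enediolate as the bis(silyl) ether (suppressing Dieckmann condensation); the methyl carbon lies on the mirror plane, so no stereocentre arises.

Step 2
Reactants: 2 4-methyl-1,2-bis(trimethylsilyloxy)cyclopent-1-ene; 3 3-methylcyclopent-2-en-1-one
Product: 4 cis-anti-cis tricyclic ketone (7S): ring A cyclopentanone (C10=O) and the C1–C5 cyclopentane cis-fused on opposite faces of the C6–C7–C1–C5 cyclobutane; C7 methyl and H6 cis; trimethylsilyloxy groups on C1 and C5; C3 methyl anti to the cyclobutane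
Conditions: 3 (1 equiv), 2 (5 equiv), oxazaborolidine from (S)-α,α-bis(3,5-dimethylphenyl)prolinol and 2,4,6-trifluorophenylboronic acid (50 mol%), AlBr3 (50 mol%), CH2Cl2, −75 °C, hν (366 nm); Et3N quench at −75 °C
Reagents that add atoms: none
Why: Proposed new method: the enone, bound through its C10 carbonyl to the boron of the AlBr3-activated oxazaborolidine, is excited at 366 nm and its triplet adds through the β-carbon C7 to C1 of the electron-rich enediol ether to give a 1,4-diradical that, after spin inversion, closes the C6–C5 bond. The closest known reactions are the uncatalysed [2+2] photocycloaddition of cyclic enones to 1,2-bis(silyloxy)cycloalkenes and the oxazaborolidine–AlBr3-catalysed enantioselective intermolecular [2+2] photocycloaddition of cyclic enones to simple alkenes, whose combination on a cyclopentenone and a silyl enediol ether is untested. The one ring formed, the cyclobutane C6–C7–C1–C5, closes by intermolecular [2+2] cycloaddition, its second bond by recombination of the 1,4-diradical, and it must be cis-fused to ring A because a trans-fused bicyclo[3.2.0]heptanone is too strained. C7 is set by the catalyst, whose aryl group covers one enone face so that the alkene adds to the Si face of C7, C6 follows from the cis fusion, C1 and C5 from exo approach that keeps the two five-membered rings anti, and C3 from attack anti to its methyl group. The only selectivity the route needs is the enone face, because the symmetric alkene removes any head-to-head versus head-to-tail question and C1, C3, C5 and C6 are all destroyed or re-equilibrated later. Dark Mukaiyama–Michael addition and loss of silyl groups should be slow at −75 °C, since conjugate addition would have to join two fully substituted carbons, and the reaction is quenched cold with Et3N before warming.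

Step 3
Reactants: 4 tricyclic ketone
Product: 5 enol triflate of 4 (C9=C10, C10–OSO2CF3)
Conditions: KHMDS, THF, −78 °C; then PhNTf2, −78 → 0 °C
Reagents that add atoms: N-phenylbis(trifluoromethanesulfonimide), O=S(=O)(N(c1ccccc1)S(=O)(=O)C(F)(F)F)C(F)(F)F
Why: Kinetic enolate formation and O-triflation occur at the C9 methylene because the only other α-hydrogen sits on cyclobutane carbon C6, whose enolate would place a double bond at the strained ring fusion, and the silyl ethers are inert to the amide base.

Step 4
Reactants: 5 enol triflate
Product: 6 C10-isopropyl alkene (C9=C10) with the C1 and C5 silyl ethers retained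
Conditions: i-PrMgCl, Fe(acac)3 (5 mol%), THF/NMP, −30 °C
Reagents that add atoms: isopropylmagnesium chloride, CC(C)[Mg]Cl
Why: Iron-catalysed Kumada-type cross-coupling of an alkenyl triflate with an alkyl Grignard reagent is fast at low temperature, accepts secondary alkyl groups and leaves silyl ethers untouched.

Step 5
Reactants: 6 isopropyl alkene
Product: 7 9,10-epoxide with the oxygen on the convex face of ring A (cis to H6 and the C7 methyl)
Conditions: dimethyldioxirane, acetone/CH2Cl2, −20 → 0 °C
Reagents that add atoms: dimethyldioxirane, CC1(C)OO1
Why: Electrophilic epoxidation of the electron-rich trisubstituted alkene by the neutral dioxirane should occur on the convex face of the bicyclo[3.2.0] unit, because the concave face is covered by the cyclobutane and its C1 and C5 silyloxy groups, which places the C10–O bond cis to the C7 methyl.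

Step 6
Reactants: 7 epoxide
Product: 8 tertiary alcohol: C10–OH cis to the C7 methyl, isopropyl on the concave face, C9 now CH2, silyl ethers retained
Conditions: LiEt3BH, THF, 0 → 40 °C; aqueous work-up
Reagents that add atoms: none
Why: SN2 hydride opening of a trisubstituted epoxide takes place at the less substituted C9, so the oxygen stays on C10 with its configuration unchanged.

Step 7
Reactants: 8 bis(silyl ether) alcohol
Product: 9 triol (C1–OH, C5–OH on the cyclobutane, C10–OH)
Conditions: K2CO3 (cat.), MeOH, rt
Reagents that add atoms: none
Why: Base-catalysed methanolysis of trimethylsilyl ethers is safe here because the C10 carbonyl is gone, so the freed C5 cyclobutanol can no longer open by retro-aldol (de Mayo-type) cleavage of C5–C6.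

Step 8
Reactants: 9 triol
Product: 10 cis-fused 10-hydroxy-1,5-dione (bicyclo[5.3.0]decane; H6 and C7 methyl cis; C10–OH cis to the C7 methyl)
Conditions: Pb(OAc)4, CH2Cl2, 0 °C
Reagents that add atoms: none
Why: Criegee glycol cleavage of the cis ditertiary diol through a cyclic diester of tetravalent lead, driven by release of cyclobutane strain, breaks C1–C5 to give the C1 and C5 ketones and so opens ring B, while the lone C10 alcohol has no vicinal partner.

Step 9
Reactants: 10 cis-fused dione
Product: 11 trans-fused 10-hydroxy-1,5-dione (H6 trans to the C7 methyl; C5 cis to the C10–OH and trans to the isopropyl group)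
Conditions: DBU (0.3 equiv), toluene, rt
Reagents that add atoms: none
Why: Base-mediated epimerisation through the C5 enol(ate) should favour the trans fusion, since the cis isomer holds C5, C1 and the isopropyl group on one face of ring A whereas the trans isomer puts C5 trans to the isopropyl group and within hydrogen-bonding reach of the C10 hydroxyl; C7 is quaternary and cannot change.

Step 10
Reactants: 11 trans-fused dione
Product: 12 5,10-dihydroxy-1-ketone (C5–OH on the α face, trans to the C7 methyl and cis to H6)
Conditions: Me4NBH(OAc)3, MeCN/AcOH, −30 → −10 °C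
Reagents that add atoms: none
Why: Evans–Saksena hydroxyl-directed reduction, in which the C10 hydroxyl exchanges onto boron and delivers hydride through a six-membered transition state to the β face of the C5 ketone (giving the anti 1,3-diol), while the C1 ketone has no hydroxyl in reach and is not reduced by this mild reagent.

Step 11
Reactants: 13 4-hydroxybenzoic acid
Product: 15 4-(triisopropylsilyloxy)benzoic acid, via silyl ester 14 (not isolated)
Conditions: i-Pr3SiCl, imidazole, DMF, rt; then K2CO3, THF/MeOH/H2O, 0 °C; citric acid work-up
Reagents that add atoms: chlorotriisopropylsilane, CC(C)[Si](Cl)(C(C)C)C(C)C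
Why: Silylation of both the phenol and the acid followed by selective hydrolysis of the far more labile silyl ester.

Step 12
Reactants: 12 5,10-dihydroxy-1-ketone; 15 4-(triisopropylsilyloxy)benzoic acid
Product: 16 C5 4-(triisopropylsilyloxy)benzoate (C10–OH free, C1 ketone)
Conditions: EDC·HCl, DMAP, CH2Cl2, rt
Reagents that add atoms: none
Why: Steglich esterification acylates the secondary C5 alcohol, the tertiary C10 alcohol next to the isopropyl group being too hindered to compete.

Step 13
Reactants: 16 C5 ester
Product: 18 C2=C3 enone (C1=O) with C10–OSiMe3, via bis-silyl enol ether 17 (not isolated)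
Conditions: Me3SiOTf, Et3N, CH2Cl2, 0 °C → rt; then Pd(OAc)2, MeCN, rt
Reagents that add atoms: trimethylsilyl trifluoromethanesulfonate, C[Si](C)(C)OS(=O)(=O)C(F)(F)F
Why: Saegusa–Ito oxidation, in which enolisation can only go towards C2 because C7 is quaternary and the enolate of divalent palladium loses the C3 hydrogen by β-hydride elimination (either C3 epimer can do so), giving the enone and erasing C3, while the excess silyl triflate caps the C10 alcohol.

Step 14
Reactants: 18 enone
Product: 19 allylic alcohol (C1–OH on the α face, trans to the C7 methyl)
Conditions: (S)-2-methyl-CBS-oxazaborolidine (0.3 equiv), catecholborane, toluene, −78 → −40 °C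
Reagents that add atoms: none
Why: Corey–Bakshi–Shibata 1,2-reduction, in which the ketone binds the catalyst anti to the bulky quaternary C7 and hydride is delivered to the β face of C1, the same face that Felkin-type torsional control should favour because attack there is anti to the C7–C6 bond.

Step 15
Reactants: 19 allylic alcohol; 20 angelic acid
Product: 22 C1 angelate (aryl silyl ether and C10 silyl ether retained), via mixed anhydride 21 (not isolated)
Conditions: 20, 2,4,6-trichlorobenzoyl chloride, Et3N, toluene, rt; then 19, 80 °C
Reagents that add atoms: none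
Why: Yamaguchi esterification through the mixed anhydride without DMAP, conditions chosen because they should not isomerise the Z double bond of the angelate to the tiglate, and the silylated tertiary alcohol cannot react.

Step 16
Reactants: 22 protected diester
Product: 23 CNP0273650.2 (target)
Conditions: Bu4NF, AcOH, THF, 0 °C → rt
Reagents that add atoms: none
Why: Fluoride-mediated desilylation buffered with acetic acid cleaves the aryl triisopropylsilyl ether and the tertiary trimethylsilyl ether while leaving both esters and the Z alkene intact.

**Compound list**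

1 | dimethyl 3-methylglutarate | COC(=O)CC(C)CC(=O)OC | starting material
2 | 4-methyl-1,2-bis(trimethylsilyloxy)cyclopent-1-ene | CC1CC(O[Si](C)(C)C)=C(O[Si](C)(C)C)C1 | intermediate
3 | 3-methylcyclopent-2-en-1-one | CC1=CC(=O)CC1 | starting material
4 | cis-anti-cis tricyclic photoadduct, C10 ketone, C1/C5 bis(trimethylsilyl ether) | O=C1CC[C@@]2(C)[C@@H]1[C@]1(O[Si](C)(C)C)C[C@@H](C)C[C@]21O[Si](C)(C)C | intermediate
5 | C10 enol triflate (C9=C10) | FC(F)(F)S(=O)(=O)OC1=CC[C@@]2(C)[C@@H]1[C@]1(O[Si](C)(C)C)C[C@@H](C)C[C@]21O[Si](C)(C)C | intermediate
6 | C10-isopropyl alkene (C9=C10) | CC(C)C1=CC[C@@]2(C)[C@@H]1[C@]1(O[Si](C)(C)C)C[C@@H](C)C[C@]21O[Si](C)(C)C | intermediate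
7 | convex-face 9,10-epoxide | CC(C)[C@]12O[C@H]1C[C@@]1(C)[C@@H]2[C@]2(O[Si](C)(C)C)C[C@@H](C)C[C@]12O[Si](C)(C)C | intermediate
8 | C10 tertiary alcohol, C1/C5 bis(trimethylsilyl ether) | CC(C)[C@]1(O)CC[C@@]2(C)[C@@H]1[C@]1(O[Si](C)(C)C)C[C@@H](C)C[C@]21O[Si](C)(C)C | intermediate
9 | tricyclic 1,5,10-triol | CC(C)[C@]1(O)CC[C@@]2(C)[C@@H]1[C@]1(O)C[C@@H](C)C[C@]21O | intermediate
10 | cis-fused 10-hydroxy-1,5-dione | O=C1C[C@H](C)CC(=O)[C@H]2[C@]1(C)CC[C@@]2(O)C(C)C | intermediate
11 | trans-fused 10-hydroxy-1,5-dione | O=C1C[C@H](C)CC(=O)[C@@H]2[C@]1(C)CC[C@@]2(O)C(C)C | intermediate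
12 | trans-fused 5α,10β-dihydroxy-1-ketone | O=C1C[C@H](C)C[C@H](O)[C@@H]2[C@]1(C)CC[C@@]2(O)C(C)C | intermediate
13 | 4-hydroxybenzoic acid | OC(=O)c1ccc(O)cc1 | starting material
14 | triisopropylsilyl 4-(triisopropylsilyloxy)benzoate | CC(C)[Si](OC(=O)c1ccc(O[Si](C(C)C)(C(C)C)C(C)C)cc1)(C(C)C)C(C)C | intermediate
15 | 4-(triisopropylsilyloxy)benzoic acid | CC(C)[Si](Oc1ccc(cc1)C(=O)O)(C(C)C)C(C)C | intermediate
16 | C5 4-(triisopropylsilyloxy)benzoate of 12 | O=C1C[C@H](C)C[C@H](OC(=O)c2ccc(O[Si](C(C)C)(C(C)C)C(C)C)cc2)[C@@H]2[C@]1(C)CC[C@@]2(O)C(C)C | intermediate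
17 | C1 trimethylsilyl enol ether (C1=C2) with C10–OSiMe3 | C[Si](C)(C)OC1=C[C@H](C)C[C@H](OC(=O)c2ccc(O[Si](C(C)C)(C(C)C)C(C)C)cc2)[C@@H]2[C@]1(C)CC[C@@]2(O[Si](C)(C)C)C(C)C | intermediate
18 | C2=C3 enone (C1=O) with C10–OSiMe3 | O=C1C=C(C)C[C@H](OC(=O)c2ccc(O[Si](C(C)C)(C(C)C)C(C)C)cc2)[C@@H]2[C@]1(C)CC[C@@]2(O[Si](C)(C)C)C(C)C | intermediate
19 | C1α allylic alcohol | O[C@@H]1C=C(C)C[C@H](OC(=O)c2ccc(O[Si](C(C)C)(C(C)C)C(C)C)cc2)[C@@H]2[C@]1(C)CC[C@@]2(O[Si](C)(C)C)C(C)C | intermediate
20 | angelic acid ((Z)-2-methylbut-2-enoic acid) | C/C=C(/C)C(=O)O | starting material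
21 | angelic 2,4,6-trichlorobenzoic mixed anhydride | C/C=C(/C)C(=O)OC(=O)c1c(Cl)cc(Cl)cc1Cl | intermediate
22 | C1 angelate, aryl O-triisopropylsilyl, C10 O-trimethylsilyl | C/C=C(/C)C(=O)O[C@@H]1C=C(C)C[C@H](OC(=O)c2ccc(O[Si](C(C)C)(C(C)C)C(C)C)cc2)[C@@H]2[C@]1(C)CC[C@@]2(O[Si](C)(C)C)C(C)C | intermediate
23 | CNP0273650.2 | C/C=C(/C)C(=O)O[C@@H]1C=C(C)C[C@H](OC(=O)c2ccc(O)cc2)[C@@H]2[C@]1(C)CC[C@@]2(O)C(C)C | target

**Step count and risks**

Total step count: 16. Longest linear sequence: 15 steps (1 → 23 through steps 1–10 and 12–16; step 11 is the only side branch).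

Steps most likely to fail:

1. Step 2. The enone faces may be poorly differentiated on the flat five-membered enone; the Lewis acid may strip silyl groups from the enediol ether or trigger dark conjugate addition; or it may promote retro-aldol opening of the β-silyloxy ketone as it forms. Fallback with known chemistry: set out from 2 and 3 and irradiate without Lewis acid (350 nm, Pyrex, hexane, −20 °C), the established uncatalysed enone/bis(silyloxy)alkene photocycloaddition, to obtain the racemic photoadduct F1. Add lithiated (S)-N,S-dimethyl-S-phenylsulfoximine (n-BuLi, THF, −78 °C), which should attack C10 from the convex face and give two diastereomeric adducts separable by chromatography. The diastereomer derived from the 7S ketone, the β-hydroxysulfoximine F2, is heated in toluene (110–130 °C), where it reverts to ketone and sulfoximine, and the route is rejoined at 4.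

2. Step 9. Retro-aldol cleavage of the C10–C6 bond through the tertiary alkoxide, or dehydration to a C6=C10 enone, may outrun C6 epimerisation. Fallback: set out from 10 and cap the C10 hydroxyl with N-(trimethylsilyl)imidazole (CH2Cl2, rt), which does not enolise ketones, to give the cis-fused silyl ether F3. Epimerise with DBU in toluene at 60 °C, where no alkoxide can form and the retro-aldol path is closed, to give the trans-fused silyl ether F4. Remove the silyl group with Bu4NF/AcOH in THF at 0 °C and rejoin the route at 11.

3. Step 6. Hydride has to reach C9 from the concave face past the C1 and C5 silyloxy groups, so the opening may be slow, or base-induced isomerisation of the epoxide to an allylic alcohol may take over. Fallback: set out from 6, bypassing 7, and use Mukaiyama hydration (Co(acac)2, PhSiH3, O2, i-PrOH, 0 °C; then PPh3). Hydrogen-atom transfer gives the tertiary C10 radical, which O2 should trap on the convex face; the solution is kept saturated with O2 so that trapping outruns opening of the adjacent cyclobutane. The route is rejoined at 8, and no compound outside the list is made (F0).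

Further compounds
F1 | step 2 | racemic photoadduct (racemate of 4, relative configuration as in 4; one enantiomer drawn) | O=C1CC[C@@]2(C)[C@@H]1[C@]1(O[Si](C)(C)C)C[C@@H](C)C[C@]21O[Si](C)(C)C
F2 | step 2 | β-hydroxysulfoximine from the 7S ketone (C10–OH on the concave face, C10–CH2S(O)(=NMe)Ph on the convex face, S configuration at sulfur) | O[C@]1(C[S@@](=O)(=NC)c2ccccc2)CC[C@@]2(C)[C@@H]1[C@]1(O[Si](C)(C)C)C[C@@H](C)C[C@]21O[Si](C)(C)C
F3 | step 9 | C10 trimethylsilyl ether of cis-fused dione 10 | O=C1C[C@H](C)CC(=O)[C@H]2[C@]1(C)CC[C@@]2(O[Si](C)(C)C)C(C)C
F4 | step 9 | C10 trimethylsilyl ether of trans-fused dione 11 | O=C1C[C@H](C)CC(=O)[C@@H]2[C@]1(C)CC[C@@]2(O[Si](C)(C)C)C(C)C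
F0 | step 6 | none | none
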